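**Retrosynthetic overview**
1. The target ⇐ its 15‑O‑silyl ether ⇐ an acyclic iodo‑aldehyde: one Ni/Cr operation makes the C5–C6 bond (ten‑membered carbocycle first) and the new C6 alkoxide then closes the α‑methylene γ‑lactone on the pendant acrylate ester (second ring, same flask).
2. The iodo‑aldehyde ⇐ methyl ketone + iodo‑enal by boron aldol (C2–C3) and Evans–Tishchenko reduction (C3–OAc, C1–OH, 1,3‑anti), then unmasking of C6 from a dioxolane.
3. The methyl ketone ⇐ ring‑opened 2,3‑dimethylfuran (Z keto‑enal) + a glyceraldehyde‑derived allylic bromide by indium allylation (C7–C8) and in‑flask tigloylation; the dioxolane is both the masked C6 aldehyde and the source of absolute configuration.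
4. The iodo‑enal ⇐ methyl propiolate + formaldehyde (β‑iodo Baylis–Hillman), which fixes the Z geometry of C4=C5; the Z geometry of C9=C10 comes from the furan.

Assumption: atom labels used below are C6 = lactone carbinol, C7 = ring‑fusion CH bearing C11(=C13H2)–C12(=O), C8 = tiglate carbinol, C9=C10(C14H3), C1 = free carbinol, C2 = CH2, C3 = acetate carbinol, C4(C15H2OH)=C5; (R)‑glyceraldehyde acetonide is bought as its commercial solution.

**Step 1**
Reactants: 1 2,3-dimethylfuran
Product: 2 (2Z)-3-methyl-4-oxopent-2-enal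
Conditions: mCPBA (1.0 equiv), CH2Cl2, 0 °C; used crude at once
Reagents that add atoms: mCPBA, O=C(OO)c1cccc(Cl)c1
Why: Oxidative ring opening of the furan (epoxidation of the more substituted ring double bond, then opening) gives the cis‑enedicarbonyl compound, so the Z geometry of the future C9=C10 bond comes straight from the ring and no stereocentre is formed.

**Step 2**
Reactants: 3 (4R)-2,2-dimethyl-1,3-dioxolane-4-carbaldehyde; 4 methyl acrylate
Product: 5 methyl 2-{[(4R)-2,2-dimethyl-1,3-dioxolan-4-yl](hydroxy)methyl}prop-2-enoate (both carbinol epimers)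
Conditions: DABCO (0.5 equiv), dioxane/H2O 1:1, rt, 3 d
Reagents that add atoms: none
Why: Morita–Baylis–Hillman reaction in which the new carbinol centre is formed as a mixture that is erased in step 3, while the chiral‑pool dioxolane centre is untouched.

**Step 3**
Reactants: 5 methyl 2-{[(4R)-2,2-dimethyl-1,3-dioxolan-4-yl](hydroxy)methyl}prop-2-enoate
Product: 6 methyl (2Z)-2-(bromomethyl)-3-[(4S)-2,2-dimethyl-1,3-dioxolan-4-yl]prop-2-enoate
Conditions: NBS, Me2S, CH2Cl2, 0 °C to rt
Reagents that add atoms: N-bromosuccinimide, O=C1CCC(=O)N1Br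
Why: Corey–Kim‑type activation of the allylic alcohol followed by SN2′ attack of bromide gives the rearranged primary allylic bromide, both carbinol epimers converging on the thermodynamically preferred Z alkene (dioxolane trans to the ester).

**Step 4**
Reactants: 6 methyl (2Z)-2-(bromomethyl)-3-[(4S)-2,2-dimethyl-1,3-dioxolan-4-yl]prop-2-enoate; 2 (2Z)-3-methyl-4-oxopent-2-enal
Product: 8 methyl (3R,4R,5Z)-3-[(4S)-2,2-dimethyl-1,3-dioxolan-4-yl]-6-methyl-4-{[(2E)-2-methylbut-2-enoyl]oxy}-2-methylidene-7-oxooct-5-enoate, via hydroxy ester 7 (not isolated)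
Conditions: In powder, DMF, rt, then 2, 0 °C; then tiglic anhydride, Et3N, DMAP (cat.), 0 °C to rt
Reagents that add atoms: tiglic anhydride, C/C=C(\C)C(=O)OC(=O)/C(C)=C/C
Why: Indium‑mediated Barbier‑type allylation (SE2′, chair transition state with the Z‑allylindium placing the dioxolane axial) adds chemoselectively to the aldehyde of 2 to give the 7,8‑syn adduct, attack occurring anti to the dioxolane C–O bond in the H‑eclipsed conformer so that the chiral‑pool centre sets C7 and C8, and in‑flask acylation of the indium alkoxide forestalls hemiketal and furan formation with the cis ketone.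

**Step 5**
Reactants: 9 methyl propiolate; 10 formaldehyde (as paraformaldehyde)
Product: 11 methyl (2Z)-2-(hydroxymethyl)-3-iodoprop-2-enoate
Conditions: MgI2, (CH2O)n, CH2Cl2, 0 °C to rt
Reagents that add atoms: magnesium diiodide, [Mg+2].[I-].[I-]
Why: β‑Iodo Morita–Baylis–Hillman reaction in which conjugate addition of iodide gives a magnesium iodo‑allenolate whose aldol reaction with formaldehyde delivers the Z isomer (iodine cis to the ester), the relationship that later places C3 and C6 cis on the ring alkene.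

**Step 6**
Reactants: 11 methyl (2Z)-2-(hydroxymethyl)-3-iodoprop-2-enoate
Product: 12 methyl (2Z)-2-({[tert-butyl(dimethyl)silyl]oxy}methyl)-3-iodoprop-2-enoate
Conditions: TBSCl, imidazole, DMF, 0 °C to rt
Reagents that add atoms: tert-butyldimethylsilyl chloride, CC(C)(C)[Si](C)(C)Cl
Why: Silyl ether formation protects the future C15 hydroxyl through all later steps and involves no stereocentre.

**Step 7**
Reactants: 12 methyl (2Z)-2-({[tert-butyl(dimethyl)silyl]oxy}methyl)-3-iodoprop-2-enoate
Product: 13 (2E)-2-({[tert-butyl(dimethyl)silyl]oxy}methyl)-3-iodoprop-2-en-1-ol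
Conditions: DIBAL-H (2.2 equiv), CH2Cl2, −78 °C
Reagents that add atoms: none
Why: Hydride 1,2‑reduction of the conjugated ester to the allylic alcohol leaves the vinyl iodide and its geometry intact (the descriptor changes only through the priority switch).

**Step 8**
Reactants: 13 (2E)-2-({[tert-butyl(dimethyl)silyl]oxy}methyl)-3-iodoprop-2-en-1-ol
Product: 14 (2Z)-2-({[tert-butyl(dimethyl)silyl]oxy}methyl)-3-iodoprop-2-enal
Conditions: MnO2, CH2Cl2, rt
Reagents that add atoms: none
Why: Chemoselective allylic oxidation with MnO2 gives the non‑enolisable enal without isomerising the iodo‑alkene.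

**Step 9**
Reactants: 8 methyl (3R,4R,5Z)-3-[(4S)-2,2-dimethyl-1,3-dioxolan-4-yl]-6-methyl-4-{[(2E)-2-methylbut-2-enoyl]oxy}-2-methylidene-7-oxooct-5-enoate; 14 (2Z)-2-({[tert-butyl(dimethyl)silyl]oxy}methyl)-3-iodoprop-2-enal
Product: 15 methyl (3R,4R,5Z,9S,10Z)-10-({[tert-butyl(dimethyl)silyl]oxy}methyl)-3-[(4S)-2,2-dimethyl-1,3-dioxolan-4-yl]-9-hydroxy-11-iodo-6-methyl-4-{[(2E)-2-methylbut-2-enoyl]oxy}-2-methylidene-7-oxoundeca-5,10-dienoate
Conditions: (+)-Ipc2BCl, Et3N, Et2O, 0 °C, then 14, −78 to −20 °C; H2O2, pH 7 buffer, MeOH, 0 °C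
Reagents that add atoms: none
Why: Paterson‑type boron aldol reaction in which the methyl ketone is enolised on the methyl side and the enol diisopinocampheylborinate adds under reagent control to the Si face of enal 14, setting the C3 carbinol as S.

**Step 10**
Reactants: 15 (β‑hydroxy ketone from step 9)
Product: 16 methyl (3R,4R,5Z,7S,9S,10Z)-9-acetoxy-10-({[tert-butyl(dimethyl)silyl]oxy}methyl)-3-[(4S)-2,2-dimethyl-1,3-dioxolan-4-yl]-7-hydroxy-11-iodo-6-methyl-4-{[(2E)-2-methylbut-2-enoyl]oxy}-2-methylideneundeca-5,10-dienoate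
Conditions: SmI2 (30 mol %), CH3CHO (10 equiv), THF, −10 °C
Reagents that add atoms: acetaldehyde, CC=O
Why: Evans–Tishchenko reduction in which the samarium‑bound hemiacetal of acetaldehyde delivers hydride intramolecularly to the C1 ketone through a six‑membered chair, giving the 1,3‑anti diol monoester with the acetate on O3 and the free hydroxyl at the new S‑configured C1, exactly the pattern of the target.

**Step 11**
Reactants: 16 (acetate from step 10)
Product: 18 methyl (3R,4R,5Z,7S,9S,10Z)-9-acetoxy-10-({[tert-butyl(dimethyl)silyl]oxy}methyl)-3-formyl-7-hydroxy-11-iodo-6-methyl-4-{[(2E)-2-methylbut-2-enoyl]oxy}-2-methylideneundeca-5,10-dienoate, via diol 17 (not isolated)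
Conditions: H5IO6, EtOAc, 0 °C to rt; used at once
Reagents that add atoms: none
Why: Periodic acid hydrolyses the terminal acetonide and cleaves the resulting 1,2‑diol (Malaprade glycol cleavage), unmasking the C6 aldehyde under non‑basic conditions that leave the adjacent C7 centre, the silyl ether and the esters untouched.

**Step 12**
Reactants: 18 (iodo‑aldehyde from step 11)
Product: 20 15-O-(tert-butyldimethylsilyl) derivative of the target, via hydroxy ester 19 (not isolated)
Conditions: CrCl2 (10 equiv), NiCl2 (1 mol %), DMSO/THF, 2 mM, rt; then PPTS (cat.), CH2Cl2, rt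
Reagents that add atoms: none
Why: Intramolecular Nozaki–Hiyama–Kishi reaction followed by lactonisation, in which the alkenylchromium formed with retention of the Z geometry adds to the aldehyde anti to the large C8 branch (Felkin–Anh) to close the ten‑membered ring and set C6 as R, and the resulting alkoxide acylates the neighbouring methyl ester so that the trans‑fused α‑methylene γ‑lactone closes in the same flask.

**Step 13**
Reactants: 20 15-O-(tert-butyldimethylsilyl) derivative of the target
Product: 21 target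
Conditions: HF·pyridine, pyridine, THF, 0 °C
Reagents that add atoms: none
Why: Fluoride‑mediated desilylation under buffered acidic conditions frees the primary C15 hydroxyl without acyl migration or attack on the α‑methylene lactone, and no stereocentre is touched.

**Compound list**
1 | 2,3-dimethylfuran | Cc1occc1C | starting material
2 | (2Z)-3-methyl-4-oxopent-2-enal | CC(=O)/C(C)=C\C=O | intermediate
3 | (4R)-2,2-dimethyl-1,3-dioxolane-4-carbaldehyde ((R)-glyceraldehyde acetonide) | O=C[C@H]1COC(C)(C)O1 | starting material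
4 | methyl acrylate | C=CC(=O)OC | starting material
5 | methyl 2-{[(4R)-2,2-dimethyl-1,3-dioxolan-4-yl](hydroxy)methyl}prop-2-enoate (both carbinol epimers) | C=C(C(=O)OC)C(O)[C@H]1COC(C)(C)O1 | intermediate
6 | methyl (2Z)-2-(bromomethyl)-3-[(4S)-2,2-dimethyl-1,3-dioxolan-4-yl]prop-2-enoate | COC(=O)/C(CBr)=C/[C@H]1COC(C)(C)O1 | intermediate
7 | methyl (3R,4R,5Z)-3-[(4S)-2,2-dimethyl-1,3-dioxolan-4-yl]-4-hydroxy-6-methyl-2-methylidene-7-oxooct-5-enoate | C=C(C(=O)OC)[C@@H]([C@H]1COC(C)(C)O1)[C@H](O)/C=C(C)\C(C)=O | intermediate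
8 | methyl (3R,4R,5Z)-3-[(4S)-2,2-dimethyl-1,3-dioxolan-4-yl]-6-methyl-4-{[(2E)-2-methylbut-2-enoyl]oxy}-2-methylidene-7-oxooct-5-enoate | C=C(C(=O)OC)[C@@H]([C@H]1COC(C)(C)O1)[C@H](OC(=O)/C(C)=C/C)/C=C(C)\C(C)=O | intermediate
9 | methyl propiolate | C#CC(=O)OC | starting material
10 | formaldehyde (as paraformaldehyde) | C=O | starting material
11 | methyl (2Z)-2-(hydroxymethyl)-3-iodoprop-2-enoate | COC(=O)/C(CO)=C\I | intermediate
12 | methyl (2Z)-2-({[tert-butyl(dimethyl)silyl]oxy}methyl)-3-iodoprop-2-enoate | COC(=O)/C(CO[Si](C)(C)C(C)(C)C)=C\I | intermediate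
13 | (2E)-2-({[tert-butyl(dimethyl)silyl]oxy}methyl)-3-iodoprop-2-en-1-ol | OC/C(CO[Si](C)(C)C(C)(C)C)=C\I | intermediate
14 | (2Z)-2-({[tert-butyl(dimethyl)silyl]oxy}methyl)-3-iodoprop-2-enal | O=C/C(CO[Si](C)(C)C(C)(C)C)=C\I | intermediate
15 | methyl (3R,4R,5Z,9S,10Z)-10-({[tert-butyl(dimethyl)silyl]oxy}methyl)-3-[(4S)-2,2-dimethyl-1,3-dioxolan-4-yl]-9-hydroxy-11-iodo-6-methyl-4-{[(2E)-2-methylbut-2-enoyl]oxy}-2-methylidene-7-oxoundeca-5,10-dienoate | C=C(C(=O)OC)[C@@H]([C@H]1COC(C)(C)O1)[C@H](OC(=O)/C(C)=C/C)/C=C(C)\C(=O)C[C@H](O)/C(CO[Si](C)(C)C(C)(C)C)=C\I | intermediate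
16 | methyl (3R,4R,5Z,7S,9S,10Z)-9-acetoxy-10-({[tert-butyl(dimethyl)silyl]oxy}methyl)-3-[(4S)-2,2-dimethyl-1,3-dioxolan-4-yl]-7-hydroxy-11-iodo-6-methyl-4-{[(2E)-2-methylbut-2-enoyl]oxy}-2-methylideneundeca-5,10-dienoate | C=C(C(=O)OC)[C@@H]([C@H]1COC(C)(C)O1)[C@H](OC(=O)/C(C)=C/C)/C=C(C)\[C@@H](O)C[C@H](OC(C)=O)/C(CO[Si](C)(C)C(C)(C)C)=C\I | intermediate
17 | the 1,2-diol of 16: the dioxolane is replaced by a (1S)-1,2-dihydroxyethyl group, all else unchanged | C=C(C(=O)OC)[C@@H]([C@H](O)CO)[C@H](OC(=O)/C(C)=C/C)/C=C(C)\[C@@H](O)C[C@H](OC(C)=O)/C(CO[Si](C)(C)C(C)(C)C)=C\I | intermediate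
18 | methyl (3R,4R,5Z,7S,9S,10Z)-9-acetoxy-10-({[tert-butyl(dimethyl)silyl]oxy}methyl)-3-formyl-7-hydroxy-11-iodo-6-methyl-4-{[(2E)-2-methylbut-2-enoyl]oxy}-2-methylideneundeca-5,10-dienoate | C=C(C(=O)OC)[C@@H](C=O)[C@H](OC(=O)/C(C)=C/C)/C=C(C)\[C@@H](O)C[C@H](OC(C)=O)/C(CO[Si](C)(C)C(C)(C)C)=C\I | intermediate
19 | ring-closed hydroxy ester: ten-membered Z,Z-diene carbocycle of 20 with free C6–OH and the methyl 2-propenoate unit on C7 not yet lactonised | C=C(C(=O)OC)[C@H]1[C@H](O)/C=C(/CO[Si](C)(C)C(C)(C)C)[C@@H](OC(C)=O)C[C@H](O)/C(C)=C\[C@H]1OC(=O)/C(C)=C/C | intermediate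
20 | 15-O-(tert-butyldimethylsilyl) derivative of the target | C=C1C(=O)O[C@@H]2/C=C(/CO[Si](C)(C)C(C)(C)C)[C@@H](OC(C)=O)C[C@H](O)/C(C)=C\[C@@H](OC(=O)/C(C)=C/C)[C@@H]12 | intermediate
21 | target | C=C1C(=O)O[C@@H]2/C=C(/CO)[C@@H](OC(C)=O)C[C@H](O)/C(C)=C\[C@@H](OC(=O)/C(C)=C/C)[C@@H]12 | target

**Totals**
Total steps: 13. Longest linear sequence: 9 (steps 5–13, from methyl propiolate).

**Three steps most likely to fail, each with a fallback**

Step 12 (Ni/Cr ring closure with lactonisation). The medium‑ring closure can give oligomers or the C6 epimer, and aldehyde 18 can lose the tiglate by β‑elimination. The fallback sets out from 8 and 13 and comes back to the route at 20, closing the ring at C2–C3 instead. The acetonide of 8 is cleaved with H5IO6 to the formyl keto ester F1. F1 and vinyl iodide 13 are joined intermolecularly with CrCl2 and NiCl2 (cat.), the alkoxide lactonising to the lactone alcohol F2. MnO2 oxidation gives the lactone enal F3. An intramolecular boron aldol reaction (c‑Hex2BCl, Et3N, high dilution) then closes the ten‑membered ring to the macrocyclic β‑hydroxy ketone F4, and Evans–Tishchenko reduction of F4 (SmI2 cat., CH3CHO) gives 20.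

Step 4 (indium allylation of the enedicarbonyl compound and in‑flask tigloylation). The metal may reduce 2, the adduct may cyclise to a furan before it is acylated, or facial control by the dioxolane may be weak. The fallback sets out from 6 and comes back at 7. Bromide 6 is converted with B2pin2, CuCl (cat.) and KOt‑Bu into the allylboronate methyl (2E)-3-[(4S)-2,2-dimethyl-1,3-dioxolan-4-yl]-2-[(4,4,5,5-tetramethyl-1,3,2-dioxaborolan-2-yl)methyl]prop-2-enoate F5. Its thermal allylboration of 2 (toluene, 50 °C) runs through a closed chair transition state with no reducing metal present and gives alcohol 7 after work‑up, which is tigloylated as before to 8.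

Step 9 (reagent‑controlled boron aldol). Enolisation may be slow or the facial selectivity low with this hindered enone. The fallback sets out from 8 and comes back at 15. Ketone 8 is converted (TMSOTf, Et3N, CH2Cl2, −78 °C) into the trimethylsilyl enol ether F6, which is added to 14 in a Mukaiyama aldol reaction catalysed by a tartrate‑derived chiral acyloxyborane; acidic work‑up removes the silyl group and gives 15.

**Further compounds**
F1 | step 12 | methyl (3R,4R,5Z)-3-formyl-6-methyl-4-{[(2E)-2-methylbut-2-enoyl]oxy}-2-methylidene-7-oxooct-5-enoate | C=C(C(=O)OC)[C@@H](C=O)[C@H](OC(=O)/C(C)=C/C)/C=C(C)\C(C)=O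
F2 | step 12 | lactone alcohol: trans-4,5-disubstituted 3-methylideneoxolan-2-one carrying at C5 the (1E)-2-(TBS-oxymethyl)-3-hydroxyprop-1-enyl group and at C4 the (1R,2Z)-3-methyl-4-oxo-1-(tigloyloxy)pent-2-enyl group | C=C1C(=O)O[C@H](/C=C(/CO[Si](C)(C)C(C)(C)C)CO)[C@H]1[C@H](OC(=O)/C(C)=C/C)/C=C(C)\C(C)=O
F3 | step 12 | lactone enal: F2 with the primary allylic alcohol oxidised to the aldehyde | C=C1C(=O)O[C@H](/C=C(/CO[Si](C)(C)C(C)(C)C)C=O)[C@H]1[C@H](OC(=O)/C(C)=C/C)/C=C(C)\C(C)=O
F4 | step 12 | macrocyclic β-hydroxy ketone: 20 with a C1 ketone and a free C3 hydroxyl in place of C1–OH and C3–OAc | C=C1C(=O)O[C@@H]2/C=C(/CO[Si](C)(C)C(C)(C)C)[C@@H](O)CC(=O)/C(C)=C\[C@@H](OC(=O)/C(C)=C/C)[C@@H]12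
F5 | step 4 | methyl (2E)-3-[(4S)-2,2-dimethyl-1,3-dioxolan-4-yl]-2-[(4,4,5,5-tetramethyl-1,3,2-dioxaborolan-2-yl)methyl]prop-2-enoate | COC(=O)/C(CB1OC(C)(C)C(C)(C)O1)=C/[C@H]1COC(C)(C)O1
F6 | step 9 | trimethylsilyl enol ether of 8 (methyl-side enol ether of the C1 ketone) | C=C(C(=O)OC)[C@@H]([C@H]1COC(C)(C)O1)[C@H](OC(=O)/C(C)=C/C)/C=C(C)\C(=C)O[Si](C)(C)C
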